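(The readings are simulated with made-up constants; scatter was added.)

In a one-step world, substrate would go to first product and stay there, and more reagent would simply give more of it. The earlier runs show otherwise: with 1.2 equiv of reagent, the eta flask still holds 17.4% first product at 30.0 h, while with 5.2 equiv, the zeta flask reads 0.1% at 6.00 h.

the same everywhere: substrate 49 mM
- eta: reagent 1.2 equiv; run made earlier
- zeta: reagent 5.2 equiv; run made earlier
- summer: reagent 0.800 equiv; time 30 h
- autumn: reagent 3.00 equiv; time 30 h
- spring: reagent 4.00 equiv; time 30 h

| run | time / h | first product / % | substrate / % |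
|---|---|---|---|
| eta | 2.50 | 23.2 | 40.6 |
| eta | 4.00 | 20.5 | 32.3 |
| eta | 6.00 | 22.3 | 24.5 |
| eta | 10.0 | 20.2 | 14.4 |
| eta | 20.0 | 17.4 | 7.9 |
| eta | 30.0 | 17.4 | 3.6 |
| zeta | 2.00 | 6.0 | 1.3 |
| zeta | 6.00 | 0.1 | 0.3 |
| zeta | 10.0 | 0 | 1.4 |
| zeta | 15.0 | 0 | 0.9 |
| zeta | 25.0 | 0 | 0 |
| zeta | 30.0 | 2.0 | 0.8 |

(scatter of a reading: 1 percentage point)

- amount of first product at the end, in percent of the substrate charged, for each flask in turn (summer, autumn, spring)



Turned round, the question is what autumn and spring would need for first product to stand at the end. Take its loss as pseudo-first-order, with the rate proportional to the reagent standing. The zeta fall from 6.0% to 0.1%, with reagent counted at its charge, then gives the unit halving time, the hours first product needs to halve with one equivalent of reagent standing: 3.52 h. This is a rough reading, since the later value lies within the scatter of zero.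

Halvings are then time times standing reagent over this unit time. To stay within one halving over 30 h, the autumn flask would need about 0.117 equivalents standing. If one substrate takes up at most two reagent, autumn keeps at least 1.00 equivalent, which is 8.52 halvings, and spring 17.0. From eta's reading of 23.2%, that leaves 0.0632% in autumn and <0.001% in spring. In eta, first product reads 17.4% at 20.0 h and 17.4% at 30.0 h, so those two readings show no halving. For summer, with 0.800 equiv, the halving count gives no figure, since it reckons loss and not formation.

The forecast gives 20%, 0.3% and 0.1%, holding of the large charges that “first product is destroyed, as in zeta”. Summer ends at 21.8%, autumn at <0.001% and spring at <0.001%.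

    substrate + reagent → first product + by-product (k = 0.00173 M⁻¹ s⁻¹)
    substrate + reagent → other mono adduct + by-product (k = 7.55 × 10⁻⁴ M⁻¹ s⁻¹)
    reagent + first product → double product + by-product (k = 0.00291 M⁻¹ s⁻¹)
    reagent + other mono adduct → double product + by-product (k = 0.00534 M⁻¹ s⁻¹)
    substrate + by-product → side product (k = 4.14 × 10⁻⁴ M⁻¹ s⁻¹)

Autumn already holds 0.0267% first product at 15.0 h, and 37% of its reagent charge is left at the end. Spring ends with 52% of its reagent charge, or 2.08 equivalents, and at that level the rough zeta reading of the unit halving time reckons about 17.8 halvings of first product in 30 h, an estimated half-life of 1.69 h.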